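**Retrosynthetic overview**
1. The target comes from its furyl-1,4-benzoquinone by reduction, which re-aromatises the C6 ring. The furan C5–quinone bond is cut to a C5–H furan ester and p-benzoquinone. The quinone is made in the flask by oxidising hydroquinone, and one of its four equivalent C–H sites is used. No halide, boron group or phenol protecting group is needed.
2. The senecioate ester is cut at the acyl–O bond to 3-methylbut-2-enoic acid and the (S)-prenyl carbinol, with retention at carbon.
3. The prenyl terminus is cut to an allyl group and 2-methyl-2-butene (cross-metathesis).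
4. The (S)-carbinol is cut to furan-3-carbaldehyde and a chiral allylborane. This step sets the only stereocentre.
5. Neither ring is built. The furan is bought intact. The benzenoid ring is bought as hydroquinone, de-aromatised, joined to the furan and re-aromatised last.

Assumption: the stereocentre in the given SMILES is (S) (O > furyl > CH2 > H). One step means one pot ending in one isolated product.

**Step 1**
Reactants: 1 furan-3-carbaldehyde; 2 B-allyldiisopinocampheylborane derived from (+)-α-pinene (dIpc2B-allyl; sold as a 1 M pentane solution, or made from (−)-Ipc2BOMe and allylMgBr)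
Product: 4 (S)-1-(furan-3-yl)but-3-en-1-ol, via Ipc2B borinate 3 (not isolated)
Conditions: 2 (1.2 equiv), Et2O–pentane, −100 °C, 1 h; then 3 M NaOH, 30% H2O2, 0 °C → rt
Reagents that add atoms: B-allyldiisopinocampheylborane 2 (allyl group), C=CCB([C@@H]1C[C@@H]2C[C@H]([C@H]1C)C2(C)C)[C@@H]1C[C@@H]2C[C@H]([C@H]1C)C2(C)C
Why: Brown asymmetric allylboration, in which the isopinocampheyl groups of the (+)-α-pinene-derived reagent leave only the Si face of the aldehyde open in the closed chair transition state, so the (S)-carbinol forms in the same sense and at the same ≥95% ee level as with benzaldehyde and other furan- and thiophenecarbaldehydes, and the alkaline peroxide work-up leaves the furan intact.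

**Step 2**
Reactants: 4 (S)-1-(furan-3-yl)but-3-en-1-ol; 5 2-methyl-2-butene; 6 3-methylbut-2-enoic acid (senecioic acid)
Product: 8 (S)-1-(furan-3-yl)-4-methylpent-3-en-1-yl 3-methylbut-2-enoate, via prenyl carbinol 7 (not isolated)
Conditions: (a) 5–CH2Cl2 1:1, second-generation Grubbs catalyst (H2IMes)(PCy3)Cl2Ru=CHPh (3 mol %), 38 °C, 6 h; (b) cool to 0 °C, 6 (1.5 equiv), DCC (1.5 equiv), DMAP (0.2 equiv), 0 °C → rt, 12 h; filter
Reagents that add atoms: 2-methyl-2-butene 5, CC=C(C)C; 3-methylbut-2-enoic acid 6, CC(C)=CC(=O)O
Why: Olefin cross-metathesis in excess 2-methyl-2-butene exchanges =CH2 for =CMe2 (propene leaves) without touching the furan or the carbinol centre, and the Steglich esterification that follows forms only the acyl–O bond, so the (S) configuration is retained, while the spent ruthenium species and the volatile alkene are inert to DCC/DMAP and allow one pot.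

**Step 3 (key step)**
Reactants: 8 (S)-1-(furan-3-yl)-4-methylpent-3-en-1-yl 3-methylbut-2-enoate; 9 hydroquinone
Product: 12 (S)-1-[5-(2,5-dihydroxyphenyl)furan-3-yl]-4-methylpent-3-en-1-yl 3-methylbut-2-enoate (target), via p-benzoquinone 10 (not isolated), via furylbenzoquinone 11 (not isolated)
Conditions: (a) 9 (3.0 equiv), Ag2O (3.0 equiv), MgSO4, acetone, rt, 30 min, filtered through Celite into (b) 8 (1.0 equiv), Pd(OAc)2 (10 mol %), acetone–AcOH 4:1, 40 °C, Ar, dark, 16 h; (c) EtOAc, sat. aq Na2S2O4, rt, 10 min, water washes
Reagents that add atoms: hydroquinone 9, Oc1ccc(O)cc1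
Why: Proposed new method: Pd(OAc)2 palladates the furan α-positions reversibly (concerted metalation–deprotonation), only the unhindered C5–Pd species remote from the branched C3 substituent inserts into one of the four equivalent CH=CH positions of freshly made 10, enolisation and protonolysis then release the furylhydroquinone and divalent palladium, excess 10 dehydrogenates part of it to 11, and dithionite converges everything to the aromatic 12, while the weakly acidic, base-free medium leaves the ester and the stereocentre alone; the closest known reaction type is the Fujiwara–Moritani-type dehydrogenative C–H/C–H coupling of quinones with furans and thiophenes by Pd(OAc)2, together with the tandem oxidation/C–H coupling of hydroquinones with arenes.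

**Compound list**
1 | furan-3-carbaldehyde | O=Cc1ccoc1 | starting material
2 | B-allyldiisopinocampheylborane from (+)-α-pinene (each isopinocampheyl has the spatial arrangement of (−)-isopinocampheol) | C=CCB([C@@H]1C[C@@H]2C[C@H]([C@H]1C)C2(C)C)[C@@H]1C[C@@H]2C[C@H]([C@H]1C)C2(C)C | starting material
3 | (S)-1-(furan-3-yl)but-3-en-1-yl diisopinocampheylborinate | C=CC[C@H](OB([C@@H]1C[C@@H]2C[C@H]([C@H]1C)C2(C)C)[C@@H]1C[C@@H]2C[C@H]([C@H]1C)C2(C)C)c1ccoc1 | intermediate
4 | (S)-1-(furan-3-yl)but-3-en-1-ol | C=CC[C@H](O)c1ccoc1 | intermediate
5 | 2-methyl-2-butene | CC=C(C)C | starting material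
6 | 3-methylbut-2-enoic acid | CC(C)=CC(=O)O | starting material
7 | (S)-1-(furan-3-yl)-4-methylpent-3-en-1-ol | CC(C)=CC[C@H](O)c1ccoc1 | intermediate
8 | (S)-1-(furan-3-yl)-4-methylpent-3-en-1-yl 3-methylbut-2-enoate | CC(C)=CC[C@H](OC(=O)C=C(C)C)c1ccoc1 | intermediate
9 | hydroquinone (benzene-1,4-diol) | Oc1ccc(O)cc1 | starting material
10 | p-benzoquinone | O=C1C=CC(=O)C=C1 | intermediate
11 | (S)-1-[5-(3,6-dioxocyclohexa-1,4-dien-1-yl)furan-3-yl]-4-methylpent-3-en-1-yl 3-methylbut-2-enoate | CC(C)=CC[C@H](OC(=O)C=C(C)C)c1coc(C2=CC(=O)C=CC2=O)c1 | intermediate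
12 | (S)-1-[5-(2,5-dihydroxyphenyl)furan-3-yl]-4-methylpent-3-en-1-yl 3-methylbut-2-enoate | CC(C)=CC[C@H](OC(=O)C=C(C)C)c1coc(-c2cc(O)ccc2O)c1 | target

**Total step count:** 3 (three pots; isolated products 4, 8 and 12)
**Longest linear sequence:** 3 (1 → 4 → 8 → 12)

**Steps most likely to fail**

Step 3 carries the most risk.
- Palladation or insertion may occur partly at furan C2.
- Divalent palladium with quinone in AcOH may attack the prenyl group, either by π-allyl formation or by allylic acetoxylation.
- A second furylation of 11, furan homocoupling or palladium black may cut the yield.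
- The C5 regiochemistry must be confirmed by HMBC/NOE.

The fallback sets out from 8. A sterically governed C–H borylation ([Ir(OMe)(cod)]2, dtbpy, B2pin2, THF, rt) gives (S)-1-[5-(4,4,5,5-tetramethyl-1,3,2-dioxaborolan-2-yl)furan-3-yl]-4-methylpent-3-en-1-yl 3-methylbut-2-enoate F1. Suzuki–Miyaura coupling of F1 with commercial 2-bromohydroquinone (PdCl2(dppf), K3PO4, degassed THF–H2O, 45 °C) comes back to the route at 12.

Step 1 is the next risk.
- The ee depends on the −100 °C, salt-free regime.
- Compound 4 is volatile.
- Compound 4 must be separated from the terpene alcohol by-product.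

The fallback sets out from 1. AllylMgBr (THF, 0 °C) gives racemic 1-(furan-3-yl)but-3-en-1-ol F2. An enzymatic kinetic resolution follows (Burkholderia cepacia lipase, vinyl acetate, MTBE, 30 °C, to about 52% conversion). It acetylates the (R)-enantiomer to (R)-1-(furan-3-yl)but-3-en-1-yl acetate F3 and leaves the (S)-alcohol, which comes back to the route at 4.

Step 2 is the third risk.
- The metathesis half is dependable.
- DMAP-activated senecioic acid can deconjugate through a vinylketene to the 3-methylbut-3-enoate.
- It can also end as the N-acylurea with this hindered carbinol.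

The fallback sets out from 7, now isolated after the metathesis. Acylation with diethylphosphonoacetic acid (DCC, DMAP, CH2Cl2), which has no γ-hydrogen to lose, gives (S)-1-(furan-3-yl)-4-methylpent-3-en-1-yl 2-(diethoxyphosphoryl)acetate F4. A Horner–Wadsworth–Emmons reaction with acetone (NaH, THF, 0 °C → rt) then builds the conjugated C=C after the acylation and comes back to the route at 8.

**Further compounds**
F1 | step 3 | (S)-1-[5-(4,4,5,5-tetramethyl-1,3,2-dioxaborolan-2-yl)furan-3-yl]-4-methylpent-3-en-1-yl 3-methylbut-2-enoate | CC(C)=CC[C@H](OC(=O)C=C(C)C)c1coc(B2OC(C)(C)C(C)(C)O2)c1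
F2 | step 1 | racemic 1-(furan-3-yl)but-3-en-1-ol | C=CCC(O)c1ccoc1
F3 | step 1 | (R)-1-(furan-3-yl)but-3-en-1-yl acetate | C=CC[C@@H](OC(C)=O)c1ccoc1
F4 | step 2 | (S)-1-(furan-3-yl)-4-methylpent-3-en-1-yl 2-(diethoxyphosphoryl)acetate | CC(C)=CC[C@H](OC(=O)CP(=O)(OCC)OCC)c1ccoc1
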